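**Compound numbering used throughout:** 1 naphthazarin, 2 its leuco tetrol, 3 tetramethyl ether, 4 aryl bromide, 5 cyclopropanecarbonitrile, 6 aryl cyclopropyl nitrile, 7 ketimine magnesium salt, 8 methyl ketone, 9 isopropenyl cyclopropane, 10 angelic acid, 11 cyclopropylcarbinyl cation, 12 cyclobutyl cation, 13 tetramethoxy ester, 14 dimethoxyquinone ester, 15 target. Ring A is the oxygenated ring that carries the side chain (C1–C4), ring B the other oxygenated ring (C5–C8), ring C the cyclobutane (C1'–C4').

## Analysis of the target

Compound 15 is a naphthazarin: ring A is a 1,4-quinone, ring B carries hydroxyls at C5 and C8 that are hydrogen-bonded to the peri carbonyls, and C2 of ring A bears ring C. Ring C is a cyclobutane in which C1' carries ring A and the ester oxygen, C2' carries two methyl groups, and C3' and C4' are methylenes. C1' is the only stereocentre and is R; it is fully substituted and sits between the quaternary C2' and a ring carbon with an ortho substituent. The acyl group is that of angelic acid, whose Z double bond slips to the E (tiglate) geometry under acid, base, heat or nucleophiles. The tertiary ester can ionise or eliminate, and the naphthazarin is redox-active, a Michael acceptor and a pair of fast-exchanging tautomers in which rings A and B swap roles. The hard points are the acylation of a C1' hydroxyl in so crowded a position with an acid that isomerises, and the setting of a stereocentre whose two ring flanks differ only as CMe2 against CH2. The strategy rests on the array aryl–C1'(O)–C2'(CH3)2 inside a four-membered ring. This is what results when a 1-arylcyclopropyl dimethylcarbinyl cation enlarges to a cyclobutyl cation and is trapped at oxygen. C2'–C3' can therefore come from a 1,2-shift and C1'–O from ion capture, provided ring A is still an electron-rich arene at that moment.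

## Retrosynthetic reasoning

**15 to 14.** The two O–H groups of ring B are traced back to O–CH3 bonds. Methyl ethers are the phenol protection that survives every organometallic step of the front end. In 14 each of them lies peri to a quinone carbonyl, so a Lewis acid can cleave them by chelation at low temperature. The forward reaction has to remove two methyl groups and leave a tertiary ester and a Z alkene alone.

**14 to 13.** Ring A of 14 is taken back to the para-dimethoxy arene of 13. This is a change of oxidation level, not a skeletal cut, but its place in the sequence is dictated by the key step. Ring A must be an electron-rich arene when C1' becomes cationic and a quinone only afterwards, when the same electron demand protects the ester from ionisation. The forward oxidation has to pick two of four methoxy groups. Which ring it picks is not critical, because oxidation of either ring leads after the last demethylation to the same tautomeric naphthazarin 15.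

**13 to 9 and 10.** Compound 13 is cut at C1'–O and at C2'–C3' together. Cutting C1'–O alone would leave a tertiary hydroxyl to be acylated between a quaternary carbon and an ortho-substituted arene. Cutting both bonds leads through cyclobutyl cation 12 and, by reversal of a 1,2-shift, through cyclopropylcarbinyl cation 11 to alkene 9 and angelic acid 10. Ring C, the stereocentre and the ester bond then arise in one operation in which every atom of 9 and 10 ends up in 13, and no hydroxyl at C1' is ever handled. The forward reaction has to protonate 9 at its terminal carbon, let a cyclopropane bond migrate, and deliver 10 to one face of planar 12 under the control of a chiral counteranion, cold enough that 13 does not ionise again.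

**9 to 8.** The terminal C=CH2 bond of 9 is cut to ketone 8 and a one-carbon ylide. An alkene is preferred over a tertiary alcohol as the cation source because protonation releases nothing that could compete with 10 for cation 12. The forward reaction is a methylenation of a hindered ketone.

**8 to 6 via 7.** The C–CH3 bond of the acetyl group is cut, which leads to nitrile 6. A methyl organometallic adds to a nitrile only once, since the imine salt 7 is inert until it is hydrolysed, and the nitrile is also the group that makes the next disconnection possible.

**6 to 4 and 5.** The bond between C2 of the naphthalene and the quaternary cyclopropane carbon is cut, which gives aryl bromide 4 and cyclopropanecarbonitrile 5. The three-membered ring is bought intact and the quaternary carbon is made in one palladium-catalysed coupling of the nitrile anion, instead of being assembled stepwise on the arene. The forward reaction must form a C–C bond next to an ortho methoxy group on an electron-rich ring.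

**4 to 3 to 1 via 2.** The C–Br bond of 4 is cut to give 3, whose four free ring positions are equivalent, so monobromination has no regiochemical issue. The four O–CH3 bonds of 3 are cut back to tetrol 2, the two-electron reduction product of commercial naphthazarin 1. Reduction and methylation are run in one flask because 2 reoxidises in air.

## Alternatives that were turned down

**Alternative 1:** Ring A is cut at C1–C8a and C4–C4a. In the forward sense 3,6-dimethoxybenzyne A2, set free from a brominated dimethoxybenzene by a strong hindered amide base, undergoes a Diels–Alder reaction with the enantiopure 3-substituted furan A3. The product is the oxygen-bridged adduct A1, as both bridgehead diastereomers, which does not matter because the bridge is destroyed later.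
- For: the plan is convergent, the aryne is symmetric so there is no regiochemistry to control, and aryne–furan cycloadditions are dependable. The stereocentre arrives ready-made and never passes through a cation.
- Against: all the difficulty of the target is moved into A3, a tertiary carbinol between a quaternary carbon and a heteroaryl ring, which needs an asymmetric ketone addition of no generality or a resolution. After the cycloaddition the bridge must be aromatised under acid with an allylic tertiary silyl ether present, the ring oxidised to the quinone, the silyl group removed and the free tertiary hydroxyl acylated with 10. That acylation is the hindered, isomerisation-prone step that the chosen route never has to run.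
- Comparison: this alternative is stronger on the security of the configuration once A3 is in hand. The chosen strategy offers instead one step that makes ring C, the stereocentre and the ester, no protecting group on the C1' oxygen, and a route of 8 steps against well over ten.

**Alternative 2:** Ring C is cut at C1'–C2' and C3'–C4'. The arylketene A5, generated from the arylacetyl chloride with a tertiary amine and activated by a Lewis acid, adds to 2-methylpropene A6 in a [2+2] cycloaddition to give cyclobutanone A4. C1'–O is then made by oxygenation of the enolate.
- For: the cycloaddition is a known reaction type that works with unactivated alkenes, its regiochemistry follows the polarity of the partners, and both ring bonds form at once from a cheap gas.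
- Against: the carbonyl of A4 lies at the carbon that is C4' of the target, a methylene, so an oxygen is brought in only to be removed. That removal has to be done next to a tertiary benzylic oxygen on a strained ring that is prone to ring contraction. The stereocentre would have to come from face-selective hydroxylation of a fully substituted, aryl-conjugated enolate with a chiral oxygen-transfer reagent, which is hard to predict. The hindered acylation with 10 remains as well.
- Comparison: this alternative is stronger in that its ring-forming step is precedented. The chosen strategy offers the correct oxidation level at every ring carbon from the start and introduces the oxygen directly as the ester.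

**Alternative 3:** Ring C is cut at C3'–C4'. The five-membered sulfone A8 is halogenated next to sulfur under strongly basic conditions, closes to the three-membered sulfone and loses its sulfonyl group as a gas (Ramberg–Bäcklund reaction). The ring contracts to cyclobutene A7.
- For: the stereocentre is present before the contraction and is not touched by it, and no cation is formed near it.
- Against: A8 still needs a tertiary aryl carbinol as a single enantiomer, which is the same unsolved problem as in alternative 1. The carbanion next to sulfur at C2 of A8 is beta to the silyloxy group, so loss of that group competes directly with the contraction. The double bond of A7 is made only to be hydrogenated. Removal of a hindered tertiary silyl ether and the acylation with 10 follow before the two end-game steps.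
- Comparison: this alternative is stronger on configurational safety. The chosen strategy offers a far shorter sequence and avoids both the redundant alkene and the tertiary alcohol acylation.

Key step: step 6

Remark: the sense of induction of the chiral acid cannot be predicted for this new ion pair. It is assumed that the catalyst antipode that delivers (R)-13 is found in a first screen; both antipodes are equally accessible.

Remark: 15 is drawn as the tautomer with ring A as the quinone. The naphthazarin tautomers interconvert fast and are treated as one compound.

## Route

Step 1
Reactants: 1 naphthazarin (5,8-dihydroxynaphthalene-1,4-dione)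
Product: 3 1,4,5,8-tetramethoxynaphthalene, via naphthalene-1,4,5,8-tetrol 2 (not isolated)
Conditions: Na2S2O4, aq NaOH, n-Bu4NBr (cat.), THF/H2O, Ar, rt; then Me2SO4, 0 °C to rt
Reagents that add atoms: dimethyl sulfate, COS(=O)(=O)OC
Why: Reductive O-methylation: Na2S2O4 reduces the quinone to the air-sensitive tetrol 2, and its four phenoxides are then methylated under phase-transfer conditions (Williamson ether synthesis); running both events in one flask under argon avoids reoxidation.

Step 2
Reactants: 3 1,4,5,8-tetramethoxynaphthalene
Product: 4 2-bromo-1,4,5,8-tetramethoxynaphthalene
Conditions: NBS (1.0 equiv), CH2Cl2, 0 °C to rt, dark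
Reagents that add atoms: N-bromosuccinimide, O=C1CCC(=O)N1Br
Why: Electrophilic aromatic bromination of a very electron-rich arene; the four free positions of 3 are equivalent by symmetry, so a first substitution can only give 4, and one equivalent of reagent at low temperature limits a second one.

Step 3
Reactants: 4 2-bromo-1,4,5,8-tetramethoxynaphthalene; 5 cyclopropanecarbonitrile
Product: 6 1-(1,4,5,8-tetramethoxynaphthalen-2-yl)cyclopropane-1-carbonitrile
Conditions: Pd2(dba)3 (2.5 mol %), 4,6-bis(diphenylphosphino)-10H-phenoxazine (6 mol %), LiN(SiMe3)2, cyclopentyl methyl ether, 70 °C
Reagents that add atoms: none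
Why: Palladium-catalysed alpha-arylation of a nitrile: zerovalent palladium inserts into the C–Br bond, the lithiated nitrile displaces bromide, and the wide-bite-angle bisphosphine drives C–C reductive elimination to the quaternary carbon. The small cyclopropyl anion should tolerate the ortho methoxy group, and 6 has no alpha hydrogen, so it cannot react a second time.

Step 4
Reactants: 6 1-(1,4,5,8-tetramethoxynaphthalen-2-yl)cyclopropane-1-carbonitrile
Product: 8 1-[1-(1,4,5,8-tetramethoxynaphthalen-2-yl)cyclopropyl]ethan-1-one, via ketimine magnesium salt 7 (not isolated)
Conditions: MeMgBr (3 equiv), CuBr (5 mol %), THF/toluene, 70 °C; then 1 M HCl, 0 °C to rt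
Reagents that add atoms: methylmagnesium bromide, C[Mg]Br; water, O
Why: Grignard addition to a nitrile stops at the N-magnesio ketimine 7, which is not electrophilic, and dilute acid then hydrolyses it to ketone 8. Copper catalysis is a known aid for hindered nitriles, and 6 has no alpha hydrogen that could be removed instead.

Step 5
Reactants: 8 1-[1-(1,4,5,8-tetramethoxynaphthalen-2-yl)cyclopropyl]ethan-1-one
Product: 9 1,4,5,8-tetramethoxy-2-[1-(prop-1-en-2-yl)cyclopropyl]naphthalene
Conditions: Ph3PCH3Br, KOt-Bu, THF, 0 °C to 65 °C
Reagents that add atoms: methyltriphenylphosphonium bromide, C[P+](c1ccccc1)(c1ccccc1)c1ccccc1.[Br-]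
Why: Wittig methylenation; the unstabilised ylide is reactive enough for a ketone next to a quaternary carbon when warmed, and the basic, non-acidic medium leaves the donor-substituted cyclopropane intact.

Step 6
Reactants: 9 1,4,5,8-tetramethoxy-2-[1-(prop-1-en-2-yl)cyclopropyl]naphthalene; 10 angelic acid ((2Z)-2-methylbut-2-enoic acid)
Product: 13 (1R)-2,2-dimethyl-1-(1,4,5,8-tetramethoxynaphthalen-2-yl)cyclobutyl (2Z)-2-methylbut-2-enoate, via cyclopropylcarbinyl cation 11 (not isolated), via cyclobutyl cation 12 (not isolated)
Conditions: confined chiral imidodiphosphorimidate Brønsted acid (IDPi, N-triflyl, 3,3'-diaryl-BINOL backbones, 5 mol %), 10 (5 equiv), CHCl3/methylcyclohexane (0.05 M), −40 °C; Et3N at −40 °C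
Reagents that add atoms: none
Why: Proposed new method: the chiral acid protonates the terminal CH2 of the isopropenyl group of 9 (Markovnikov) to give the tertiary cyclopropylcarbinyl cation 11; a cyclopropane C–C bond held parallel to the empty p orbital then shifts from the aryl-bearing carbon to the carbinyl carbon, forming C2'–C3' and placing the charge on the aryl-bearing carbon as cyclobutyl cation 12, which is stabilised by the ortho-methoxylated naphthalene. The closest known reaction types are the cyclopropylcarbinyl-to-cyclobutyl rearrangement (as in protio-semipinacol enlargements of alkenylcyclopropanes) and the asymmetric Wagner–Meerwein shifts and alkene hydrofunctionalisations catalysed by imidodiphosphorimidate acids; enantioselective intermolecular capture of such a cation by a carboxylic acid has not been shown. Ring C is not closed by a cyclisation but by a three-to-four ring enlargement through a suprafacial 1,2-alkyl shift, and the two enantiotopic cyclopropane methylenes lead to the same achiral cation. The stereocentre C1' is created only when 10 adds through oxygen to one face of planar 12; the face is chosen by the chiral counteranion, which holds 12 in its pocket and delivers the acid by hydrogen bonding, with the CMe2 and CH2 flanks and the single ortho methoxy group giving the pocket a shape to recognise. Capture has to outrun loss of a C4' proton, Friedel–Crafts attack by a second arene and capture of 11 before the shift; elimination would give a strained cyclobutene, the cationic carbon is neopentylic and shielded against bulky carbon nucleophiles, 12 is far more stable than 11, and the excess of 10 supplies a small nucleophile. Because ionisation of 13 is the microscopic reverse, the temperature is kept low, the acid is chosen no stronger than needed to protonate the alkene, and the mixture is quenched cold with amine to keep the ester and its configuration. The Z double bond of 10 is not involved, since only the carboxyl group reacts.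

Step 7
Reactants: 13 (1R)-2,2-dimethyl-1-(1,4,5,8-tetramethoxynaphthalen-2-yl)cyclobutyl (2Z)-2-methylbut-2-enoate
Product: 14 (1R)-1-(5,8-dimethoxy-1,4-dioxo-1,4-dihydronaphthalen-2-yl)-2,2-dimethylcyclobutyl (2Z)-2-methylbut-2-enoate
Conditions: (NH4)2Ce(NO3)6 (2.5 equiv), MeCN/H2O, 0 °C, 15 min
Reagents that add atoms: water, O
Why: Oxidative demethylation of a para-dimethoxyarene by two equivalents of tetravalent cerium: the arene radical cation is attacked by water at the methoxy-bearing carbons and methanol is lost, so the quinone oxygens come from water. The ring A methoxy groups next to the bulky C2 substituent are twisted out of conjugation and are expected to react first; oxidation of ring B instead would converge after step 8, because the two demethylated forms are tautomers of one naphthazarin. Short contact at 0 °C limits acid solvolysis of the tertiary ester, and C1' is not involved.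

Step 8
Reactants: 14 (1R)-1-(5,8-dimethoxy-1,4-dioxo-1,4-dihydronaphthalen-2-yl)-2,2-dimethylcyclobutyl (2Z)-2-methylbut-2-enoate
Product: 15 (1R)-1-(5,8-dihydroxy-1,4-dioxo-1,4-dihydronaphthalen-2-yl)-2,2-dimethylcyclobutyl (2Z)-2-methylbut-2-enoate
Conditions: BCl3, CH2Cl2, −78 to −40 °C; then H2O
Reagents that add atoms: none
Why: Chelation-assisted Lewis acid ether cleavage: BCl3 binds each peri methoxy oxygen together with the neighbouring quinone carbonyl and chloride removes the methyl group at low temperature, conditions under which isolated esters are normally left alone. The ester now sits on an electron-poor quinone carbon, so ionisation at C1' is disfavoured and the R configuration and the Z geometry should be kept.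

## Compound list

1 | naphthazarin (5,8-dihydroxynaphthalene-1,4-dione) | O=C1C=CC(=O)c2c(O)ccc(O)c12 | starting material
2 | naphthalene-1,4,5,8-tetrol (leuco form, present as its sodium salt) | Oc1ccc(O)c2c(O)ccc(O)c12 | intermediate
3 | 1,4,5,8-tetramethoxynaphthalene | COc1ccc(OC)c2c(OC)ccc(OC)c12 | intermediate
4 | 2-bromo-1,4,5,8-tetramethoxynaphthalene | COc1ccc(OC)c2c(OC)c(Br)cc(OC)c12 | intermediate
5 | cyclopropanecarbonitrile | N#CC1CC1 | starting material
6 | 1-(1,4,5,8-tetramethoxynaphthalen-2-yl)cyclopropane-1-carbonitrile | COc1ccc(OC)c2c(OC)c(C3(C#N)CC3)cc(OC)c12 | intermediate
7 | N-bromomagnesio imine of 1-[1-(1,4,5,8-tetramethoxynaphthalen-2-yl)cyclopropyl]ethan-1-one | COc1ccc(OC)c2c(OC)c(C3(C(C)=N[Mg]Br)CC3)cc(OC)c12 | intermediate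
8 | 1-[1-(1,4,5,8-tetramethoxynaphthalen-2-yl)cyclopropyl]ethan-1-one | COc1ccc(OC)c2c(OC)c(C3(C(C)=O)CC3)cc(OC)c12 | intermediate
9 | 1,4,5,8-tetramethoxy-2-[1-(prop-1-en-2-yl)cyclopropyl]naphthalene | COc1ccc(OC)c2c(OC)c(C3(C(C)=C)CC3)cc(OC)c12 | intermediate
10 | angelic acid ((2Z)-2-methylbut-2-enoic acid) | C/C=C(/C)C(=O)O | starting material
11 | 2-[1-(1,4,5,8-tetramethoxynaphthalen-2-yl)cyclopropyl]propan-2-ylium (ion pair with the catalyst anion) | COc1ccc(OC)c2c(OC)c(C3([C+](C)C)CC3)cc(OC)c12 | intermediate
12 | 2,2-dimethyl-1-(1,4,5,8-tetramethoxynaphthalen-2-yl)cyclobutan-1-ylium (ion pair with the catalyst anion) | COc1ccc(OC)c2c(OC)c([C+]3CCC3(C)C)cc(OC)c12 | intermediate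
13 | (1R)-2,2-dimethyl-1-(1,4,5,8-tetramethoxynaphthalen-2-yl)cyclobutyl (2Z)-2-methylbut-2-enoate | C/C=C(/C)C(=O)O[C@]1(c2cc(OC)c3c(OC)ccc(OC)c3c2OC)CCC1(C)C | intermediate
14 | (1R)-1-(5,8-dimethoxy-1,4-dioxo-1,4-dihydronaphthalen-2-yl)-2,2-dimethylcyclobutyl (2Z)-2-methylbut-2-enoate | C/C=C(/C)C(=O)O[C@]1(C2=CC(=O)c3c(OC)ccc(OC)c3C2=O)CCC1(C)C | intermediate
15 | (1R)-1-(5,8-dihydroxy-1,4-dioxo-1,4-dihydronaphthalen-2-yl)-2,2-dimethylcyclobutyl (2Z)-2-methylbut-2-enoate | C/C=C(/C)C(=O)O[C@]1(C2=CC(=O)c3c(O)ccc(O)c3C2=O)CCC1(C)C | target

## Step count and weak points

Total: 8 steps. Longest linear sequence: 8 steps, from 1 to 15; 5 and 10 are bought.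

**Step 6 (key step, proposed new method).** Three things are most likely to go wrong. Capture of a planar, long-lived benzylic cation may show poor facial selectivity. The ester may re-ionise under the acid, which erodes the enantiomeric purity and opens the way to proton loss and Friedel–Crafts alkylation of a second arene. The addition equilibrium for so crowded an ester may also lie on the wrong side. The fallback uses known chemistry and sets out from 4. Bromine–lithium exchange with n-BuLi in THF at −78 °C and addition of the aryllithium to 2,2-dimethylcyclobutan-1-one (available from specialist suppliers) should give racemic 2,2-dimethyl-1-(1,4,5,8-tetramethoxynaphthalen-2-yl)cyclobutan-1-ol F1. Preparative chromatography on a chiral stationary phase would separate the (1R)-alcohol F2 from the (1S)-alcohol F3, which is set aside. Deprotonation of F2 with KN(SiMe3)2 at −78 °C and acylation with angelic anhydride F4, made from 10 with N,N'-dicyclohexylcarbodiimide, would give 13, where the route is rejoined at step 7. The price is the hindered acylation that the main route avoids and the loss of half the material.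

**Step 8.** The Lewis acid may trigger loss of the tertiary ester by ionisation or elimination, Z to E isomerisation of the angelate, addition of chloride to the quinone, or cleavage of only one ether. The ester is most exposed if ring B was the ring oxidised in step 7. The fallback sets out from 14 and replaces the Lewis acid by a redox sequence. A second oxidative demethylation with AgO and aqueous HNO3 in acetone should give (1R)-2,2-dimethyl-1-(1,4,5,8-tetraoxo-1,4,5,8-tetrahydronaphthalen-2-yl)cyclobutyl (2Z)-2-methylbut-2-enoate F5. Two-electron reduction of F5 with aqueous Na2S2O4 would give 15 directly.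

**Step 7.** The tertiary benzylic ester may solvolyse in the acidic aqueous nitrate medium before ring A is oxidised, the strained C1'–C2' bond may fragment at the radical-cation stage, and ring B may be oxidised in place of ring A. The fallback sets out from 13 and avoids acid during the oxidation. Anodic oxidation at a platinum anode in methanol with 1 % KOH at 0 °C should give the quinone bis(dimethyl ketal) (1R)-1-(1,1,4,4,5,8-hexamethoxy-1,4-dihydronaphthalen-2-yl)-2,2-dimethylcyclobutyl (2Z)-2-methylbut-2-enoate F6. Hydrolysis of F6 with aqueous acetic acid at room temperature would give 14.

**Step 3.** Oxidative addition into the electron-rich, ortho-substituted C–Br bond may be slow, so that protodebromination and catalyst decay take over. The fallback sets out from 3 and builds the cyclopropane on the arene by classical chemistry. Vilsmeier–Haack formylation (POCl3, DMF) should give 1,4,5,8-tetramethoxynaphthalene-2-carbaldehyde F7. Reductive cyanation with tosylmethyl isocyanide and KOt-Bu followed by methanol (Van Leusen reaction) would give 2-(1,4,5,8-tetramethoxynaphthalen-2-yl)acetonitrile F8. Double alkylation of F8 with 1,2-dibromoethane under phase transfer (50 % NaOH, benzyltriethylammonium chloride) would give 6, one step later than in the main route.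

## Further compounds

F1 | step 6 | rac-2,2-dimethyl-1-(1,4,5,8-tetramethoxynaphthalen-2-yl)cyclobutan-1-ol | COc1ccc(OC)c2c(OC)c(C3(O)CCC3(C)C)cc(OC)c12
F2 | step 6 | (1R)-2,2-dimethyl-1-(1,4,5,8-tetramethoxynaphthalen-2-yl)cyclobutan-1-ol | O[C@]1(c2cc(OC)c3c(OC)ccc(OC)c3c2OC)CCC1(C)C
F3 | step 6 | (1S)-2,2-dimethyl-1-(1,4,5,8-tetramethoxynaphthalen-2-yl)cyclobutan-1-ol | O[C@@]1(c2cc(OC)c3c(OC)ccc(OC)c3c2OC)CCC1(C)C
F4 | step 6 | angelic anhydride ((2Z)-2-methylbut-2-enoic anhydride) | C/C=C(/C)C(=O)OC(=O)/C(C)=C\C
F5 | step 8 | (1R)-2,2-dimethyl-1-(1,4,5,8-tetraoxo-1,4,5,8-tetrahydronaphthalen-2-yl)cyclobutyl (2Z)-2-methylbut-2-enoate | C/C=C(/C)C(=O)O[C@]1(C2=CC(=O)C3=C(C2=O)C(=O)C=CC3=O)CCC1(C)C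
F6 | step 7 | (1R)-1-(1,1,4,4,5,8-hexamethoxy-1,4-dihydronaphthalen-2-yl)-2,2-dimethylcyclobutyl (2Z)-2-methylbut-2-enoate | C/C=C(/C)C(=O)O[C@]1(C2=CC(OC)(OC)c3c(OC)ccc(OC)c3C2(OC)OC)CCC1(C)C
F7 | step 3 | 1,4,5,8-tetramethoxynaphthalene-2-carbaldehyde | COc1ccc(OC)c2c(OC)c(C=O)cc(OC)c12
F8 | step 3 | 2-(1,4,5,8-tetramethoxynaphthalen-2-yl)acetonitrile | COc1ccc(OC)c2c(OC)c(CC#N)cc(OC)c12
A1 | alternative 1 | 2-[(1R)-2,2-dimethyl-1-(triethylsilyloxy)cyclobutyl]-5,8-dimethoxy-1,4-dihydro-1,4-epoxynaphthalene (both bridgehead diastereomers) | CC[Si](CC)(CC)O[C@]1(C2=CC3OC2c2c(OC)ccc(OC)c23)CCC1(C)C
A2 | alternative 1 | 3,6-dimethoxybenzyne | COC1=CC=C(OC)C#C1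
A3 | alternative 1 | triethyl{[(1R)-1-(furan-3-yl)-2,2-dimethylcyclobutyl]oxy}silane | CC[Si](CC)(CC)O[C@]1(c2ccoc2)CCC1(C)C
A4 | alternative 2 | 3,3-dimethyl-2-(1,4,5,8-tetramethoxynaphthalen-2-yl)cyclobutan-1-one (racemic) | COc1ccc(OC)c2c(OC)c(C3C(=O)CC3(C)C)cc(OC)c12
A5 | alternative 2 | (1,4,5,8-tetramethoxynaphthalen-2-yl)ketene | COc1ccc(OC)c2c(OC)c(C=C=O)cc(OC)c12
A6 | alternative 2 | 2-methylpropene | CC(C)=C
A7 | alternative 3 | tert-butyl{[(1R)-4,4-dimethyl-1-(1,4,5,8-tetramethoxynaphthalen-2-yl)cyclobut-2-en-1-yl]oxy}dimethylsilane | CC(C)(C)[Si](C)(C)O[C@]1(c2cc(OC)c3c(OC)ccc(OC)c3c2OC)C=CC1(C)C
A8 | alternative 3 | (3S)-3-[tert-butyl(dimethyl)silyloxy]-4,4-dimethyl-3-(1,4,5,8-tetramethoxynaphthalen-2-yl)thiolane 1,1-dioxide | CC(C)(C)[Si](C)(C)O[C@]1(c2cc(OC)c3c(OC)ccc(OC)c3c2OC)CS(=O)(=O)CC1(C)C
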